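**Strategy.** Everything rests on cutting the aryl C–O bond of the dioxane oxygen that carries the CH2OH-bearing carbon (benzodioxine O-1). Only this oxygen sits para to C-6, the carbon that later bears ring C of the flavonol; with a nitrile there, its ipso carbon alone is open to SNAr. The precursor is a racemic 2-aryl-1,5-benzodioxepin-3-one in which that oxygen is still bonded to the future CH2OH carbon. In one operation, hydrogenation with dynamic kinetic resolution gives the cis-alcohol, whose alkoxide then takes over the arene (Smiles rearrangement): the seven-membered ring contracts to the trans-dioxane with both stereocentres set. The flavonol is annulated last from the nitrile-derived aldehyde.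

Key step: step 5

Remark (assumption): the (S)-xylbinap/(S)-daipen antipode of the hydrogenation catalyst is taken to give the (2R,3R)-alcohol; the sense of induction in such dynamic reductions depends on the substrate, and the mirror-image complex would be used if a first run shows the opposite sense.

**Step 1**
Reactants: 1 [4-(benzyloxy)-3-methoxyphenyl]acetic acid
Product: 4 1-[4-(benzyloxy)-3-methoxyphenyl]-3-chloropropan-2-one, via acid chloride 2 (not isolated), via diazoketone 3 (not isolated)
Conditions: (COCl)2, DMF (cat.), CH2Cl2, 0 °C to rt; concentrate; TMSCHN2 (2.2 equiv), MeCN/THF, 0 °C; then HCl (4 M in dioxane), 0 °C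
Reagents that add atoms: trimethylsilyldiazomethane C[Si](C)(C)C=[N+]=[N-] (the new CH2 carbon); hydrogen chloride Cl (the chlorine of 4); oxalyl chloride O=C(Cl)C(=O)Cl (the chlorine of intermediate 2 only)
Why: Nierenstein-type one-carbon homologation, in which the acid chloride acylates the diazoalkane (first stage of an Arndt–Eistert sequence) and HCl then converts the diazoketone into the chloromethyl ketone with loss of N2, no stereocentre being involved.

**Step 2**
Reactants: 5 3,4-dihydroxybenzonitrile; 4 1-[4-(benzyloxy)-3-methoxyphenyl]-3-chloropropan-2-one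
Product: 6 4-{3-[4-(benzyloxy)-3-methoxyphenyl]-2-oxopropoxy}-3-hydroxybenzonitrile
Conditions: K2CO3 (1.0 equiv), NaI (cat.), DMF, 0 °C to rt
Reagents that add atoms: none
Why: Williamson etherification with an α-chloroketone, in which the hydroxyl para to the nitrile is the more acidic phenol, so that one equivalent of mild base should form and alkylate that phenoxide selectively.

**Step 3**
Reactants: 6 4-{3-[4-(benzyloxy)-3-methoxyphenyl]-2-oxopropoxy}-3-hydroxybenzonitrile
Product: 7 4-{3-[4-(benzyloxy)-3-methoxyphenyl]-3-diazo-2-oxopropoxy}-3-hydroxybenzonitrile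
Conditions: 4-acetamidobenzenesulfonyl azide (1.3 equiv), DBU (2.5 equiv), MeCN, 0 °C to rt
Reagents that add atoms: 4-acetamidobenzenesulfonyl azide CC(=O)Nc1ccc(cc1)S(=O)(=O)N=[N+]=[N-]
Why: Regitz diazo transfer, in which DBU enolises the ketone toward the more acidic benzylic CH2 (aryl-conjugated enolate) and this enolate takes the diazo group from the sulfonyl azide, the extra base covering the free phenol.

**Step 4**
Reactants: 7 4-{3-[4-(benzyloxy)-3-methoxyphenyl]-3-diazo-2-oxopropoxy}-3-hydroxybenzonitrile
Product: 8 rac-2-[4-(benzyloxy)-3-methoxyphenyl]-3-oxo-3,4-dihydro-2H-1,5-benzodioxepine-8-carbonitrile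
Conditions: Rh2(OAc)4 (1 mol %), CH2Cl2, rt, slow addition of 7 at high dilution
Reagents that add atoms: none
Why: Intramolecular O–H insertion of the aryl keto carbenoid formed with dirhodium tetraacetate into the neighbouring phenol (oxonium ylide, then proton shift) should close the seven-membered ring, and the new C-2 stereocentre is deliberately left racemic because step 5 equilibrates it.

**Step 5**
Reactants: 8 rac-2-[4-(benzyloxy)-3-methoxyphenyl]-3-oxo-3,4-dihydro-2H-1,5-benzodioxepine-8-carbonitrile
Product: 10 (2R,3R)-3-[4-(benzyloxy)-3-methoxyphenyl]-2-(hydroxymethyl)-2,3-dihydro-1,4-benzodioxine-6-carbonitrile, via cis-benzodioxepinol 9 (not isolated)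
Conditions: trans-RuCl2[(S)-xylbinap][(S)-daipen] (1 mol %), KOtBu (0.2 equiv), H2 (10 atm), iPrOH/THF, 25 °C; then vent, DMSO, KOtBu (to 0.5 equiv), 60 °C, dry conditions
Reagents that add atoms: none
Why: KOtBu keeps the two enantiomers of 8 in fast equilibrium through the C-2 enolate while the chiral divalent-ruthenium diphosphine/diamine hydride reduces the (2R)-ketone faster and delivers hydride to the carbonyl face anti to the C-2 aryl group, so that dynamic kinetic resolution should give the cis-(2R,3R)-alkoxide of 9 (closest known type: base-mediated DKR hydrogenation of α-aryl and α-aryloxy cycloalkanones). On warming in DMSO this secondary alkoxide attacks ring carbon C-5a at the ipso position, the para cyano group taking up the charge, and the primary alkoxide is expelled, which is an O-to-O Smiles rearrangement of a 2-aryloxy alcohol. The new aryl C–O bond closes in a 5-exo-trig spiro mode through a five-membered dioxolane-type transition structure, whose collapse leaves the six-membered 1,4-dioxane ring in place of the seven-membered one, the former ring CH2 becoming the exocyclic CH2OH. The carbinol centre is set by the catalyst and the aryl-bearing centre by equilibration plus anti hydride delivery, and no bond at either stereocentre is broken in the migration, so cis-9 maps onto trans-(2R,3R)-10. The step needs migration at only one of the two aryl ether carbons, which the substrate secures because C-5a is para to the nitrile whereas C-9a is meta and unactivated, so O-1 stays in place. The isomerisation is catalytic in base and should run downhill from a seven-membered ring with a secondary alkoxide to a six-membered ring with a primary alkoxide.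

**Step 6**
Reactants: 10 (2R,3R)-3-[4-(benzyloxy)-3-methoxyphenyl]-2-(hydroxymethyl)-2,3-dihydro-1,4-benzodioxine-6-carbonitrile
Product: 12 (2R,3R)-3-[4-(benzyloxy)-3-methoxyphenyl]-2-(hydroxymethyl)-2,3-dihydro-1,4-benzodioxine-6-carbaldehyde, via aldimine 11 (not isolated)
Conditions: DIBAL-H (2.5 equiv), CH2Cl2, −78 to −20 °C; then aq. HCl (1 M), 0 °C
Reagents that add atoms: water O
Why: Partial reduction of an aryl nitrile, in which DIBAL-H adds once to give the N-aluminated aldimine that is hydrolysed to the aldehyde only on work-up, one further equivalent being consumed by the free alcohol and neither stereocentre being touched.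

**Step 7**
Reactants: 12 (2R,3R)-3-[4-(benzyloxy)-3-methoxyphenyl]-2-(hydroxymethyl)-2,3-dihydro-1,4-benzodioxine-6-carbaldehyde; 13 1-[2,4-bis(benzyloxy)-6-hydroxyphenyl]ethan-1-one
Product: 14 (E)-1-[2,4-bis(benzyloxy)-6-hydroxyphenyl]-3-{(2R,3R)-3-[4-(benzyloxy)-3-methoxyphenyl]-2-(hydroxymethyl)-2,3-dihydro-1,4-benzodioxin-6-yl}prop-2-en-1-one
Conditions: KOH (aq. 50%), EtOH/THF, rt
Reagents that add atoms: none
Why: Claisen–Schmidt aldol condensation of the methyl ketone enolate with the non-enolisable aryl aldehyde should give the (E)-chalcone under thermodynamic control, the trans-dioxane being the stable partner of any reversible aryl migration under base.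

**Step 8**
Reactants: 14 (E)-1-[2,4-bis(benzyloxy)-6-hydroxyphenyl]-3-{(2R,3R)-3-[4-(benzyloxy)-3-methoxyphenyl]-2-(hydroxymethyl)-2,3-dihydro-1,4-benzodioxin-6-yl}prop-2-en-1-one
Product: 16 5,7-bis(benzyloxy)-2-{(2R,3R)-3-[4-(benzyloxy)-3-methoxyphenyl]-2-(hydroxymethyl)-2,3-dihydro-1,4-benzodioxin-6-yl}-3-hydroxy-4H-chromen-4-one, via dihydroflavonol 15 (not isolated)
Conditions: H2O2 (30% aq.), NaOH (aq. 2 M), MeOH/THF, 0 °C to rt
Reagents that add atoms: hydrogen peroxide OO
Why: Algar–Flynn–Oyamada reaction, in which alkaline hydrogen peroxide converts the 2'-hydroxychalcone by oxidative 6-endo cyclisation into the dihydroflavonol, which is dehydrogenated in the same medium to the flavonol so that its two transient stereocentres disappear.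

**Step 9**
Reactants: 16 5,7-bis(benzyloxy)-2-{(2R,3R)-3-[4-(benzyloxy)-3-methoxyphenyl]-2-(hydroxymethyl)-2,3-dihydro-1,4-benzodioxin-6-yl}-3-hydroxy-4H-chromen-4-one
Product: 17 2,3-dehydrosilybin A
Conditions: H2 (1 atm), Pd/C (10 wt %), EtOAc/MeOH, rt, stopped after uptake of three equivalents
Reagents that add atoms: none
Why: Hydrogenolysis of the three primary benzyl aryl ethers over palladium on carbon, in which the pyranone double bond of the flavonol is not reduced and the secondary, ring-bound benzylic ether of the dioxane should be cleaved much more slowly, so the stereocentres are kept.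

**Compound list**
1 | [4-(benzyloxy)-3-methoxyphenyl]acetic acid | COc1cc(CC(=O)O)ccc1OCc1ccccc1 | starting material
2 | [4-(benzyloxy)-3-methoxyphenyl]acetyl chloride (not isolated) | COc1cc(CC(=O)Cl)ccc1OCc1ccccc1 | intermediate
3 | 1-[4-(benzyloxy)-3-methoxyphenyl]-3-diazopropan-2-one (not isolated) | COc1cc(CC(=O)C=[N+]=[N-])ccc1OCc1ccccc1 | intermediate
4 | 1-[4-(benzyloxy)-3-methoxyphenyl]-3-chloropropan-2-one | COc1cc(CC(=O)CCl)ccc1OCc1ccccc1 | intermediate
5 | 3,4-dihydroxybenzonitrile | N#Cc1ccc(O)c(O)c1 | starting material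
6 | 4-{3-[4-(benzyloxy)-3-methoxyphenyl]-2-oxopropoxy}-3-hydroxybenzonitrile | COc1cc(CC(=O)COc2ccc(C#N)cc2O)ccc1OCc1ccccc1 | intermediate
7 | 4-{3-[4-(benzyloxy)-3-methoxyphenyl]-3-diazo-2-oxopropoxy}-3-hydroxybenzonitrile | COc1cc(C(=[N+]=[N-])C(=O)COc2ccc(C#N)cc2O)ccc1OCc1ccccc1 | intermediate
8 | rac-2-[4-(benzyloxy)-3-methoxyphenyl]-3-oxo-3,4-dihydro-2H-1,5-benzodioxepine-8-carbonitrile | COc1cc(C2Oc3cc(C#N)ccc3OCC2=O)ccc1OCc1ccccc1 | intermediate
9 | (2R,3R)-2-[4-(benzyloxy)-3-methoxyphenyl]-3-hydroxy-3,4-dihydro-2H-1,5-benzodioxepine-8-carbonitrile (cis; formed as its potassium alkoxide; not isolated) | COc1cc([C@H]2Oc3cc(C#N)ccc3OC[C@H]2O)ccc1OCc1ccccc1 | intermediate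
10 | (2R,3R)-3-[4-(benzyloxy)-3-methoxyphenyl]-2-(hydroxymethyl)-2,3-dihydro-1,4-benzodioxine-6-carbonitrile (trans) | COc1cc([C@H]2Oc3cc(C#N)ccc3O[C@@H]2CO)ccc1OCc1ccccc1 | intermediate
11 | aldimine of 12 (CH=NH in place of CHO; present in the flask as its N-diisobutylaluminium derivative; not isolated) | COc1cc([C@H]2Oc3cc(C=N)ccc3O[C@@H]2CO)ccc1OCc1ccccc1 | intermediate
12 | (2R,3R)-3-[4-(benzyloxy)-3-methoxyphenyl]-2-(hydroxymethyl)-2,3-dihydro-1,4-benzodioxine-6-carbaldehyde | COc1cc([C@H]2Oc3cc(C=O)ccc3O[C@@H]2CO)ccc1OCc1ccccc1 | intermediate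
13 | 1-[2,4-bis(benzyloxy)-6-hydroxyphenyl]ethan-1-one | CC(=O)c1c(O)cc(OCc2ccccc2)cc1OCc1ccccc1 | starting material
14 | (E)-1-[2,4-bis(benzyloxy)-6-hydroxyphenyl]-3-{(2R,3R)-3-[4-(benzyloxy)-3-methoxyphenyl]-2-(hydroxymethyl)-2,3-dihydro-1,4-benzodioxin-6-yl}prop-2-en-1-one | COc1cc([C@H]2Oc3cc(/C=C/C(=O)c4c(O)cc(OCc5ccccc5)cc4OCc4ccccc4)ccc3O[C@@H]2CO)ccc1OCc1ccccc1 | intermediate
15 | 5,7-bis(benzyloxy)-2-{(2R,3R)-3-[4-(benzyloxy)-3-methoxyphenyl]-2-(hydroxymethyl)-2,3-dihydro-1,4-benzodioxin-6-yl}-3-hydroxy-2,3-dihydro-4H-chromen-4-one (mixture at C-2 and C-3 of ring C; not isolated) | COc1cc([C@H]2Oc3cc(C4Oc5cc(OCc6ccccc6)cc(OCc6ccccc6)c5C(=O)C4O)ccc3O[C@@H]2CO)ccc1OCc1ccccc1 | intermediate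
16 | 5,7-bis(benzyloxy)-2-{(2R,3R)-3-[4-(benzyloxy)-3-methoxyphenyl]-2-(hydroxymethyl)-2,3-dihydro-1,4-benzodioxin-6-yl}-3-hydroxy-4H-chromen-4-one | COc1cc([C@H]2Oc3cc(-c4oc5cc(OCc6ccccc6)cc(OCc6ccccc6)c5c(=O)c4O)ccc3O[C@@H]2CO)ccc1OCc1ccccc1 | intermediate
17 | 2,3-dehydrosilybin A, 3,5,7-trihydroxy-2-[(2R,3R)-3-(4-hydroxy-3-methoxyphenyl)-2-(hydroxymethyl)-2,3-dihydro-1,4-benzodioxin-6-yl]-4H-chromen-4-one | COc1cc([C@H]2Oc3cc(-c4oc5cc(O)cc(O)c5c(=O)c4O)ccc3O[C@@H]2CO)ccc1O | target

**Step count and risks**
Total step count: 9. Longest linear sequence: 9 steps (from 1 to 17; 5 and 13 enter at steps 2 and 7).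

Steps most likely to fail:

- **Step 5.** The arene may fail to migrate, because a cyano group activates the ipso carbon only moderately, and the alkoxide base may begin to hydrate the nitrile before migration is complete. In the fallback the two events are run apart and the migration is done on a more strongly activated arene. It sets out from 8: transfer hydrogenation with dynamic kinetic resolution (RuCl(p-cymene)(TsDPEN), HCO2H/Et3N, CH2Cl2, rt; the TsDPEN antipode that gives the (2R,3R) product is chosen by trial) should give the cis-alcohol 9, now isolated. DIBAL-H (CH2Cl2, −78 °C, then aq. HCl) would convert its nitrile into (2R,3R)-2-[4-(benzyloxy)-3-methoxyphenyl]-3-hydroxy-3,4-dihydro-2H-1,5-benzodioxepine-8-carbaldehyde F1. K2CO3 in DMSO at 60 °C should then contract F1 by the same Smiles rearrangement, now driven by the para formyl group, directly to aldehyde 12, where the route is rejoined (step 6 is then not needed).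

- **Step 8.** The 6'-benzyloxy group of the chalcone may divert the oxidative cyclisation into 5-exo closure (aurone formation) instead of the 6-endo closure that leads to the flavonol. The fallback sets out from 14: I2 (cat.) in DMSO at 120 °C should cyclise and dehydrogenate the chalcone to the flavone 5,7-bis(benzyloxy)-2-{(2R,3R)-3-[4-(benzyloxy)-3-methoxyphenyl]-2-(hydroxymethyl)-2,3-dihydro-1,4-benzodioxin-6-yl}-4H-chromen-4-one F2. Dimethyldioxirane (acetone/CH2Cl2, 0 °C) would epoxidise its C-2/C-3 double bond to the flavone 2,3-epoxide F3, and a trace of TsOH should open and tautomerise this to the flavonol 16, where the route is rejoined.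

- **Step 4.** The carbenoid may dimerise, insert intermolecularly or attack an electron-rich arene instead of closing the seven-membered ring. The fallback replaces the carbenoid by an ionic ring closure and sets out from 7: HBr (48% aq.) in CH2Cl2 at 0 °C should protonate the diazo carbon and capture bromide to give 4-{3-[4-(benzyloxy)-3-methoxyphenyl]-3-bromo-2-oxopropoxy}-3-hydroxybenzonitrile F4. K2CO3 in acetone at high dilution should then close the ring by intramolecular Williamson etherification to ketone 8, where the route is rejoined.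

**Further compounds**
F1 | step 5 | (2R,3R)-2-[4-(benzyloxy)-3-methoxyphenyl]-3-hydroxy-3,4-dihydro-2H-1,5-benzodioxepine-8-carbaldehyde | COc1cc([C@H]2Oc3cc(C=O)ccc3OC[C@H]2O)ccc1OCc1ccccc1
F2 | step 8 | 5,7-bis(benzyloxy)-2-{(2R,3R)-3-[4-(benzyloxy)-3-methoxyphenyl]-2-(hydroxymethyl)-2,3-dihydro-1,4-benzodioxin-6-yl}-4H-chromen-4-one | COc1cc([C@H]2Oc3cc(-c4cc(=O)c5c(OCc6ccccc6)cc(OCc6ccccc6)cc5o4)ccc3O[C@@H]2CO)ccc1OCc1ccccc1
F3 | step 8 | 2,3-epoxide of F2 (mixture at the two oxirane carbons) | COc1cc([C@H]2Oc3cc(C45OC4C(=O)c4c(OCc6ccccc6)cc(OCc6ccccc6)cc4O5)ccc3O[C@@H]2CO)ccc1OCc1ccccc1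
F4 | step 4 | 4-{3-[4-(benzyloxy)-3-methoxyphenyl]-3-bromo-2-oxopropoxy}-3-hydroxybenzonitrile (racemic) | COc1cc(C(Br)C(=O)COc2ccc(C#N)cc2O)ccc1OCc1ccccc1
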